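1. In the delta run at 30.0 h, 53.3% of the substrate charged is still in neither product, so what to watch is how the material divides between the two.

| flask | substrate | second nucleophile | solid first nucleophile | remark | time |
|---|---|---|---|---|---|
| eta | 17 mM | 51 mM | 170 mM | run made earlier |  |
| delta | 26 mM | 51 mM | 170 mM | run made earlier |  |
| flask | 34 mM | 51.0 mM | 170 mM |  | 40 h |

| run | time / h | other capture product / % | target / % |
|---|---|---|---|
| eta | 2.50 | 5.9 | 0.5 |
| eta | 6.00 | 10.4 | 0 |
| eta | 15.0 | 25.2 | 0.9 |
| eta | 30.0 | 39.9 | 1.7 |
| delta | 4.00 | 9.6 | 1.1 |
| delta | 12.0 | 22.3 | 0.1 |
| delta | 20.0 | 29.6 | 1.7 |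
| delta | 30.0 | 42.8 | 3.9 |

(scatter of a reading: 1 percentage point)

- at the start none of the solid first nucleophile is in solution

- ratio of other capture product to target at 80 min
- ratio of other capture product to target at 40 h
- which of other capture product and target there is more of at 40 h

2. The flask looks nearly like delta: it has the same 51.0 mM of c(second nucleophile) and the same 170 mM of solid, but 34 mM of substrate against 26 mM. Going from eta to delta raised the substrate from 17 mM to 26 mM, yet other capture product at 30.0 h moved just from 39.9% to 42.8%, with a scatter of 1 percentage point. So we expect the flask's percentages to run close to delta's.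

3. Our own reckoning takes the two nucleophiles as competing for the same thing, so at a fixed charge of solid we let the ratio of other capture product to target follow c(second nucleophile). The target readings at 30.0 h differ by 2.2 points, and we treat that as noise and pool them. The split, a selectivity factor, is the pooled ratio at that time per unit of charged c(second nucleophile): 0.290 mM⁻¹. Assuming it holds unchanged from that time to the flask's 40 h, it gives a ratio of 14.8, with other capture product ahead. For 80 min we give no number, since the earliest target reading, in eta, is 0.5% with a scatter of 1 point.

4. The forecast says a ratio of 300 at 80 min and 7 at 40 h, with other capture product ahead. It read the higher delta target as “perhaps helped by released product”, where we pool.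

5. The flask gives a ratio of 82.7 at 80 min and 15.1 at 40 h, and at 40 h other capture product leads, with 47.6% against 3.16% of target.

    solid first nucleophile ⇌ first nucleophile, rate k1*(cs1 - [first nucleophile]) while solid is left; crystals form when [first nucleophile] > cs1 (solubility = 20.0 mM, k = 0.00160 min⁻¹)
    second nucleophile + intermediate → other capture product (k = 11.0 M⁻¹ min⁻¹)
    target ⇌ isomer of the product (K = 2.80, k = 0.00120 min⁻¹)
    intermediate → solvolysis product (k = 0.0860 min⁻¹)
    first nucleophile + intermediate → target (k = 5.60 M⁻¹ min⁻¹)
    2 first nucleophile → homo dimer (k = 0.00730 M⁻¹ min⁻¹)
    substrate → intermediate (k = 4.20 × 10⁻⁴ min⁻¹)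

In the flask, substrate went to the intermediate throughout, with a half-life of 28 h by that step, and 36% still stood at 40.0 h, beside 47.6% of other capture product. Meanwhile the solid fed first nucleophile, from none to 6.25 mM at 4.00 h and 16.7 mM at 40.0 h, while target, with a net turnover of 7.05% of the substrate charged up to 40 h, passed into isomer of the product (3.89%) with a relaxation half-life, both ways together, of 7.09 h, shorter than the run.

6. For the neighbour charged with 20 mM of second nucleophile, the split gives 5.80. The computed ratio there at 40 h is 5.11, from 31.7% of other capture product and 6.21% of target.

All runs are simulated with constants of no real substance; the scatter is artificial.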